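**Retrosynthetic overview**

- Feature: in the cycloheptane the methylene C5 lies between carbinol C6 and ring-fusion carbon C4, and C4 carries the lactone α-carbon Ca. A C4=C5 1,1-disubstituted alkene with an ester-bearing CaH2 can therefore serve as the ene partner of a C6 aldehyde.
- Key disconnection C5–C6: a Lewis-acid type two carbonyl-ene cyclisation of aldehyde 25 closes the seven-membered carbocycle (first ring), sets C6 and leaves C4=Ca.
- Aldehyde 25 comes from D-tartrate (C2, C3): C1 by chelation-controlled alkenyl-Grignard addition to a ketone, C7 by hydrogenation of a temporary α-methylene lactone, C4–Ca by enol triflate/Reformatsky cross-coupling.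
- After the ene: OH-directed hydrogenation (C4), ester methylenation, acid-triggered closure of the γ-lactone (second ring), C2 acylation, then C8 aldehyde → propenyl carbinol (Nozaki–Hiyama–Kishi) → enone.

Key step: step 16

Remark on numbering: the cycloheptane carbons are C1 (carbinol carbon bearing the crotonoyl carbonyl C8), C2 (isovalerate carbon), C3 (lactone O–CH), C4 (ring-fusion CH bearing the lactone α-carbon Ca), C5 (CH2), C6 (CHOH) and C7 (CHCH3).
Remark on the chemistry: 2-bromoprop-2-en-1-ol, methyl bromoacetate, isovaleric anhydride and (E)-1-iodoprop-1-ene are taken as purchasable.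
Remark on the chemistry: the ene product is drawn with the ester cis to C3; the other geometric isomer would converge in step 17.

**Route**

Step 1
Reactants: 1 dimethyl 2,3-O-isopropylidene-D-tartrate [(4S,5S)]
Product: 2 (4S,5S)-N,N,N',N',2,2-hexamethyl-1,3-dioxolane-4,5-dicarboxamide
Conditions: Me2NH (excess, 2 M in MeOH), MeOH, rt, sealed vessel
Reagents that add atoms: dimethylamine, CNC
Why: Aminolysis of the α-alkoxy-activated methyl esters gives the C2-symmetric bis-amide without touching the trans-dioxolane stereocentres.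

Step 2
Reactants: 2 bis(dimethylamide)
Product: 3 (4S,5S)-5-acetyl-N,N,2,2-tetramethyl-1,3-dioxolane-4-carboxamide (acetyl carbon = C1, its methyl = future C8)
Conditions: MeMgBr (1.3 equiv), THF, −20 → 0 °C; aq NH4Cl
Reagents that add atoms: methylmagnesium bromide, C[Mg]Br
Why: Grignard addition to a tertiary amide stops at the chelated magnesium hemiaminal, so one amide of the symmetric diamide becomes the methyl ketone on work-up and the other is kept for C4.

Step 3
Reactants: 3 keto amide
Product: 6 α-silyloxy ketone [C8H2–OSiMe2t-Bu next to the C1 ketone], via silyl enol ether 4 (not isolated), via silyloxy epoxide 5 (not isolated)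
Conditions: t-BuMe2SiOTf, Et3N, CH2Cl2, −20 °C; then mCPBA, NaHCO3, CH2Cl2, 0 °C
Reagents that add atoms: tert-butyldimethylsilyl triflate, CC(C)(C)[Si](C)(C)OS(=O)(=O)C(F)(F)F; mCPBA, OOC(=O)c1cccc(Cl)c1
Why: Silyl enol ether formation on the methyl side followed by Rubottom oxidation (epoxidation, then 1,4-silyl shift) installs the C8 oxygen directly as its silyl ether.

Step 4
Reactants: 7 2-bromoprop-2-en-1-ol
Product: 8 (2-bromoallyloxy)(tert-butyl)dimethylsilane
Conditions: t-BuMe2SiCl, imidazole, CH2Cl2, 0 °C → rt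
Reagents that add atoms: tert-butyldimethylsilyl chloride, CC(C)(C)[Si](C)(C)Cl
Why: Standard silyl ether formation protects the allylic alcohol before metalation of the alkenyl bromide.

Step 5
Reactants: 6 α-silyloxy ketone; 8 alkenyl bromide
Product: 11 tertiary alcohol [C1 (R) bearing OH, C8H2OSi and the 3-silyloxyprop-1-en-2-yl group C7(=CH2)–C6H2OSi], via alkenyllithium 9 (not isolated), via alkenylmagnesium bromide 10 (not isolated)
Conditions: 8, t-BuLi (2 equiv), Et2O, −78 °C; MgBr2·OEt2, −78 °C; then 6, −78 → −40 °C; aq NH4Cl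
Reagents that add atoms: none
Why: Bromine–lithium exchange, transmetalation and Grignard addition under Cram chelate control (magnesium bridging the carbonyl and the dioxolane oxygen on C2, the C8 oxygen being a poorly coordinating silyl ether) deliver the alkenyl group to the face syn to C2–H and so set C1 as in the target.

Step 6
Reactants: 11 tertiary alcohol
Product: 12 triol [C6H2OH allylic, C8H2OH, tertiary C1–OH]
Conditions: Bu4NF, THF, 0 °C → rt
Reagents that add atoms: none
Why: Fluoride-mediated desilylation frees both primary hydroxyls for lactone formation.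

Step 7
Reactants: 12 triol
Product: 15 α-methylene-β-hydroxy-γ-butyrolactone [C6 carbonyl, ring oxygen from C8, exocyclic C7=CH2], via hydroxy enal 13 (not isolated), via lactol 14 (not isolated)
Conditions: MnO2 (activated, excess), CH2Cl2, rt
Reagents that add atoms: none
Why: MnO2 oxidises only the allylic primary alcohol, the enal is trapped as the five-membered lactol by the C8 hydroxyl and the lactol is oxidised on to the lactone (allylic oxidation–lactonisation cascade).

Step 8
Reactants: 15 α-methylene lactone
Product: 16 α-methyl lactone [C7 methyl cis to the dioxolanyl group, trans to the tertiary OH; C1 (R), C7 (R)]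
Conditions: H2 (1 atm), [Ir(cod)(PCy3)(py)]PF6 (5 mol %), CH2Cl2, rt
Reagents that add atoms: none
Why: Hydroxyl-directed homogeneous hydrogenation adds hydrogen from the face of the tertiary OH, which is also the face away from the bulky dioxolanyl group, so C7 is set as the target requires.

Step 9
Reactants: 16 α-methyl lactone
Product: 17 triol [C6H2OH, C8H2OH, C1–OH; C7 (S)]
Conditions: LiBH4, THF, 0 °C → rt
Reagents that add atoms: none
Why: Borohydride reduction of the lactone gives the diol while the less electrophilic tertiary amide should survive.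

Step 10
Reactants: 17 triol
Product: 18 C1/C8 acetonide with free C6 hydroxyl
Conditions: 2,2-dimethoxypropane, camphorsulfonic acid (cat.), acetone, rt
Reagents that add atoms: 2,2-dimethoxypropane, COC(C)(C)OC
Why: Thermodynamic acetonide formation selects the 1,2-diol, because the alternative 1,3-dioxane through C6–OH would force a substituent of quaternary C1 syn-axial to an acetonide methyl.

Step 11
Reactants: 18 alcohol
Product: 19 C6 triethylsilyl ether
Conditions: Et3SiCl, imidazole, CH2Cl2, 0 °C
Reagents that add atoms: chlorotriethylsilane, CC[Si](Cl)(CC)CC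
Why: Silyl ether formation with a group that can later be oxidised directly to the aldehyde.

Step 12
Reactants: 19 amide
Product: 20 methyl ketone [C4 carbonyl, new methyl = C5]
Conditions: MeMgBr (3 equiv), THF, 0 °C; aq NH4Cl
Reagents that add atoms: methylmagnesium bromide, C[Mg]Br
Why: Grignard addition to the α-alkoxy dimethylamide again stops at the hemiaminal and gives the ketone on work-up.

Step 13
Reactants: 20 methyl ketone
Product: 21 terminal enol triflate [C4(OTf)=C5H2]
Conditions: KN(SiMe3)2, THF, −78 °C; PhNTf2, −78 → −20 °C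
Reagents that add atoms: N-phenylbis(trifluoromethanesulfonimide), O=S(=O)(N(c1ccccc1)S(=O)(=O)C(F)(F)F)C(F)(F)F
Why: Kinetic deprotonation on the methyl side and O-triflation (enol triflate formation) avoid the C3 enolate, which would expel the dioxolane oxygen.

Step 14
Reactants: 21 enol triflate; 22 methyl bromoacetate
Product: 24 methyl 3-methylenebutanoate arm on C3 [C4(=C5H2)–CaH2–CO2Me], via Reformatsky reagent 23 (not isolated)
Conditions: 22, Zn dust (Me3SiCl-activated), THF, rt; then 21, Pd2(dba)3 (2.5 mol %), XPhos (10 mol %), THF, 50 °C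
Reagents that add atoms: none
Why: Negishi-type cross-coupling of the zinc ester enolate with the alkenyl triflate under zerovalent palladium forms C4–Ca and gives the β,γ-unsaturated ester without a base that could move the alkene into conjugation.

Step 15
Reactants: 24 triethylsilyl ether
Product: 25 aldehyde, the ene precursor [C6 aldehyde; C7 (R), C1 (R)]
Conditions: (COCl)2, DMSO, CH2Cl2, −78 → −30 °C; Et3N, −78 °C
Reagents that add atoms: none
Why: Primary triethylsilyl ethers are oxidised directly under Swern conditions, which unveils the aldehyde in one operation beside the alkene, ester and acetonides and keeps the α-stereocentre C7 cold.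

Step 16
Reactants: 25 aldehyde
Product: 26 cycloheptanol with exocyclic C4=Ca enoate [C6–OH trans to C7–CH3; C1 (R), C2 (S), C3 (R), C6 (R), C7 (S)]
Conditions: MeAl(OC6H2-4-Br-2,6-t-Bu2)2 (2.5 equiv, from Me3Al and 4-bromo-2,6-di-tert-butylphenol 1:2, CH2Cl2, rt), CH2Cl2, −78 → −40 °C; aq potassium sodium tartrate
Reagents that add atoms: none
Why: The oxophilic aluminium aryloxide binds the C6 aldehyde, the terminal alkene carbon C5 bonds to C6 and one Ca hydrogen passes to the aluminium-bound oxygen through a six-centre array, which moves the double bond to C4=Ca in conjugation with the ester; the closest known reaction is the Lewis-acid promoted type two intramolecular carbonyl-ene cyclisation of aldehydes to methylenecyclohexanols and methylenecycloheptanols, for which bulky methylaluminium bis(aryloxides) are established promoters. The cycloheptane closes in the type two mode because the tether C3–C2–C1–C7 hangs on the central ene carbon C4, a 7-endo closure at the alkene and 7-exo at the carbonyl. C6 is the only new stereocentre: the oxygen must lie gauche to C4 across the forming bond (axial on the nascent ring) to reach Ca–H, so the trans relation of C6–O and C7–CH3 needs the methyl anti to that oxygen, which the very bulky ligand sphere on aluminium should enforce by penalising a gauche methyl, an axial methyl costing little next to quaternary C1; a small aluminium chloride would be expected to favour the C6 epimer through the chair with equatorial methyl. Hydrogen transfer from Ca and not from C3 is secured by the freely rotating, ester-acidified CaH2 against a C3–H locked in the trans-dioxolane, and a chloride-free, non-chelating Lewis acid at low temperature is chosen so that the acetonides survive.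

Step 17
Reactants: 26 cycloheptanol
Product: 27 saturated ester [C4–H cis to C6–OH and to C3–H; C4 (S)]
Conditions: H2 (1 atm), [Ir(cod)(PCy3)(py)]PF6 (5 mol %), CH2Cl2, rt
Reagents that add atoms: none
Why: Hydroxyl-directed hydrogenation: the cationic iridium catalyst binds the axial C6 hydroxyl and delivers hydrogen to the exocyclic enoate from that face, which sets the cis ring fusion of the future lactone whatever the alkene geometry.

Step 18
Reactants: 27 alcohol
Product: 28 C6 triisopropylsilyl ether
Conditions: i-Pr3SiOTf, 2,6-lutidine, CH2Cl2, 0 °C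
Reagents that add atoms: triisopropylsilyl triflate, CC(C)[Si](OS(=O)(=O)C(F)(F)F)(C(C)C)C(C)C
Why: Silyl ether formation with the triflate overcomes the hindrance at C6 and gives an ether that survives the later acidic steps.

Step 19
Reactants: 28 ester
Product: 31 α-methylene ester [C4–C(=CH2)–CO2Me], via Mannich base 29 (not isolated), via ammonium iodide 30 (not isolated)
Conditions: LiN(i-Pr)2, THF, −78 °C; CH2=NMe2 I, −78 °C → rt; MeI, MeOH, rt; aq NaHCO3, CH2Cl2
Reagents that add atoms: N,N-dimethylmethyleneiminium iodide, C=[N+](C)C.[I-]; iodomethane, CI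
Why: α-Methylenation by Mannich reaction of the ester enolate with Eschenmoser's salt, N-methylation and mild base elimination of trimethylamine, at a stage with no free hydroxyl and no other acidic C–H.

Step 20
Reactants: 31 α-methylene ester
Product: 33 cis-fused α-methylene-γ-butyrolactone with free C2 hydroxyl and intact C1/C8 acetonide, via diol ester 32 (not isolated)
Conditions: camphorsulfonic acid (0.1 equiv), acetone–H2O (50:1), 40 °C
Reagents that add atoms: none
Why: Acid-catalysed transketalisation in acetone: the strained trans-fused C2/C3 acetonide opens reversibly and the C3 hydroxyl is removed irreversibly by lactonisation onto the cis-disposed ester, whereas the unstrained C1/C8 dioxolane is held in place by the solvent and the trans C2 hydroxyl cannot lactonise.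

Step 21
Reactants: 33 hydroxy lactone; 34 isovaleric anhydride
Product: 35 C2 isovalerate
Conditions: DMAP, Et3N, CH2Cl2, rt
Reagents that add atoms: none
Why: DMAP-catalysed esterification of the only free hydroxyl installs the 3-methylbutanoate.

Step 22
Reactants: 35 acetonide
Product: 36 diol [tertiary C1–OH, primary C8–OH]
Conditions: AcOH–H2O (4:1), 45 °C
Reagents that add atoms: none
Why: Acetal hydrolysis under mild aqueous acid spares the triisopropylsilyl ether, the isovalerate and the α-methylene lactone.

Step 23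
Reactants: 36 diol
Product: 37 bis(triethylsilyl) ether
Conditions: Et3SiOTf, 2,6-lutidine, CH2Cl2, −78 → 0 °C
Reagents that add atoms: triethylsilyl triflate, CC[Si](OS(=O)(=O)C(F)(F)F)(CC)CC
Why: Silylation protects the tertiary hydroxyl against α-ketol rearrangement of the coming α-oxy aldehyde and turns the primary hydroxyl into a directly oxidisable ether.

Step 24
Reactants: 37 bis(triethylsilyl) ether
Product: 38 C8 aldehyde
Conditions: (COCl)2, DMSO, CH2Cl2, −78 → −30 °C; Et3N
Reagents that add atoms: none
Why: Swern conditions oxidise the primary triethylsilyl ether selectively, leaving the tertiary triethylsilyl and secondary triisopropylsilyl ethers.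

Step 25
Reactants: 38 aldehyde; 39 (E)-1-iodoprop-1-ene
Product: 41 allylic alcohol [C8 carbinol, both epimers, E alkene], via propenylchromium dichloride 40 (not isolated)
Conditions: CrCl2 (4 equiv), NiCl2 (2 mol %), DMF, rt
Reagents that add atoms: none
Why: Nozaki–Hiyama–Kishi reaction: the alkenylchromium reagent forms with retention of the E geometry and adds only to the aldehyde in the presence of lactone, ester and acrylate units, and the C8 configuration is irrelevant.

Step 26
Reactants: 41 allylic alcohol
Product: 42 (E)-enone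
Conditions: Dess–Martin periodinane, NaHCO3, CH2Cl2, 0 °C → rt
Reagents that add atoms: none
Why: Dess–Martin oxidation of the only free hydroxyl gives the crotonoyl ketone.

Step 27
Reactants: 42 bis-silyl ether
Product: 43 CNP0186412.1
Conditions: HF·pyridine, pyridine, THF, 0 °C → rt
Reagents that add atoms: none
Why: Fluoride-mediated desilylation under buffered acidic conditions removes both silyl ethers without a base that could add to the Michael acceptors or shift the ester.

**Compound list**

1 | dimethyl (4S,5S)-2,2-dimethyl-1,3-dioxolane-4,5-dicarboxylate | COC(=O)[C@H]1OC(C)(C)O[C@@H]1C(=O)OC | starting material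
2 | (4S,5S)-N,N,N',N',2,2-hexamethyl-1,3-dioxolane-4,5-dicarboxamide | CN(C)C(=O)[C@H]1OC(C)(C)O[C@@H]1C(=O)N(C)C | intermediate
3 | (4S,5S)-5-acetyl-N,N,2,2-tetramethyl-1,3-dioxolane-4-carboxamide | CC(=O)[C@H]1OC(C)(C)O[C@@H]1C(=O)N(C)C | intermediate
4 | silyl enol ether of 3 | C=C(O[Si](C)(C)C(C)(C)C)[C@H]1OC(C)(C)O[C@@H]1C(=O)N(C)C | intermediate
5 | silyloxy epoxide (both epimers at the oxirane carbon) | CC(C)(C)[Si](C)(C)OC1(CO1)[C@H]2OC(C)(C)O[C@@H]2C(=O)N(C)C | intermediate
6 | (4S,5S)-5-[2-(tert-butyldimethylsilyloxy)acetyl]-N,N,2,2-tetramethyl-1,3-dioxolane-4-carboxamide | CC(C)(C)[Si](C)(C)OCC(=O)[C@H]1OC(C)(C)O[C@@H]1C(=O)N(C)C | intermediate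
7 | 2-bromoprop-2-en-1-ol | OCC(Br)=C | starting material
8 | (2-bromoallyloxy)(tert-butyl)dimethylsilane | CC(C)(C)[Si](C)(C)OCC(Br)=C | intermediate
9 | [3-(tert-butyldimethylsilyloxy)prop-1-en-2-yl]lithium | [Li]C(=C)CO[Si](C)(C)C(C)(C)C | intermediate
10 | [3-(tert-butyldimethylsilyloxy)prop-1-en-2-yl]magnesium bromide | Br[Mg]C(=C)CO[Si](C)(C)C(C)(C)C | intermediate
11 | tertiary alcohol, C1 (R), bis-silyl ether | CC(C)(C)[Si](C)(C)OCC(=C)[C@@](O)(CO[Si](C)(C)C(C)(C)C)[C@H]1OC(C)(C)O[C@@H]1C(=O)N(C)C | intermediate
12 | triol | OCC(=C)[C@@](O)(CO)[C@H]1OC(C)(C)O[C@@H]1C(=O)N(C)C | intermediate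
13 | hydroxy enal | O=CC(=C)[C@@](O)(CO)[C@H]1OC(C)(C)O[C@@H]1C(=O)N(C)C | intermediate
14 | lactol (both anomers) | C=C1C(O)OC[C@@]1(O)[C@H]2OC(C)(C)O[C@@H]2C(=O)N(C)C | intermediate
15 | α-methylene-β-hydroxy-γ-butyrolactone | C=C1C(=O)OC[C@@]1(O)[C@H]2OC(C)(C)O[C@@H]2C(=O)N(C)C | intermediate
16 | α-methyl-β-hydroxy-γ-butyrolactone, methyl trans to OH | C[C@H]1C(=O)OC[C@@]1(O)[C@H]2OC(C)(C)O[C@@H]2C(=O)N(C)C | intermediate
17 | triol, C7 (S), C1 (R) | OC[C@H](C)[C@@](O)(CO)[C@H]1OC(C)(C)O[C@@H]1C(=O)N(C)C | intermediate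
18 | C1/C8 acetonide, free C6–OH | OC[C@H](C)[C@@]1(COC(C)(C)O1)[C@H]2OC(C)(C)O[C@@H]2C(=O)N(C)C | intermediate
19 | C6 triethylsilyl ether amide | CC[Si](CC)(CC)OC[C@H](C)[C@@]1(COC(C)(C)O1)[C@H]2OC(C)(C)O[C@@H]2C(=O)N(C)C | intermediate
20 | C4 methyl ketone | CC[Si](CC)(CC)OC[C@H](C)[C@@]1(COC(C)(C)O1)[C@H]2OC(C)(C)O[C@@H]2C(C)=O | intermediate
21 | enol triflate | CC[Si](CC)(CC)OC[C@H](C)[C@@]1(COC(C)(C)O1)[C@H]2OC(C)(C)O[C@@H]2C(=C)OS(=O)(=O)C(F)(F)F | intermediate
22 | methyl bromoacetate | COC(=O)CBr | starting material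
23 | bromo(2-methoxy-2-oxoethyl)zinc | COC(=O)C[Zn]Br | intermediate
24 | β,γ-unsaturated ester, C6 triethylsilyl ether | CC[Si](CC)(CC)OC[C@H](C)[C@@]1(COC(C)(C)O1)[C@H]2OC(C)(C)O[C@@H]2C(=C)CC(=O)OC | intermediate
25 | aldehyde, ene precursor | O=C[C@H](C)[C@@]1(COC(C)(C)O1)[C@H]2OC(C)(C)O[C@@H]2C(=C)CC(=O)OC | intermediate
26 | cycloheptanol with exocyclic C4=Ca enoate | CC1(C)O[C@@H]2/C(=C\C(=O)OC)C[C@@H](O)[C@H](C)[C@@]3(COC(C)(C)O3)[C@H]2O1 | intermediate
27 | saturated hydroxy ester, C4 (S) | CC1(C)O[C@@H]2[C@H](CC(=O)OC)C[C@@H](O)[C@H](C)[C@@]3(COC(C)(C)O3)[C@H]2O1 | intermediate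
28 | C6 triisopropylsilyl ether | CC1(C)O[C@@H]2[C@H](CC(=O)OC)C[C@@H](O[Si](C(C)C)(C(C)C)C(C)C)[C@H](C)[C@@]3(COC(C)(C)O3)[C@H]2O1 | intermediate
29 | Mannich base (both epimers at Ca) | CC1(C)O[C@@H]2[C@H](C(CN(C)C)C(=O)OC)C[C@@H](O[Si](C(C)C)(C(C)C)C(C)C)[C@H](C)[C@@]3(COC(C)(C)O3)[C@H]2O1 | intermediate
30 | trimethylammonium iodide | CC1(C)O[C@@H]2[C@H](C(C[N+](C)(C)C)C(=O)OC)C[C@@H](O[Si](C(C)C)(C(C)C)C(C)C)[C@H](C)[C@@]3(COC(C)(C)O3)[C@H]2O1.[I-] | intermediate
31 | α-methylene ester | CC1(C)O[C@@H]2[C@H](C(=C)C(=O)OC)C[C@@H](O[Si](C(C)C)(C(C)C)C(C)C)[C@H](C)[C@@]3(COC(C)(C)O3)[C@H]2O1 | intermediate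
32 | C2,C3-diol ester | O[C@@H]1[C@H](C(=C)C(=O)OC)C[C@@H](O[Si](C(C)C)(C(C)C)C(C)C)[C@H](C)[C@@]2(COC(C)(C)O2)[C@H]1O | intermediate
33 | α-methylene lactone, free C2–OH | C=C1C(=O)O[C@@H]2[C@H]1C[C@@H](O[Si](C(C)C)(C(C)C)C(C)C)[C@H](C)[C@@]3(COC(C)(C)O3)[C@H]2O | intermediate
34 | isovaleric anhydride | CC(C)CC(=O)OC(=O)CC(C)C | starting material
35 | C2 isovalerate | C=C1C(=O)O[C@@H]2[C@H]1C[C@@H](O[Si](C(C)C)(C(C)C)C(C)C)[C@H](C)[C@@]3(COC(C)(C)O3)[C@H]2OC(=O)CC(C)C | intermediate
36 | C1,C8-diol | C=C1C(=O)O[C@@H]2[C@H]1C[C@@H](O[Si](C(C)C)(C(C)C)C(C)C)[C@H](C)[C@@](O)(CO)[C@H]2OC(=O)CC(C)C | intermediate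
37 | bis(triethylsilyl) ether | C=C1C(=O)O[C@@H]2[C@H]1C[C@@H](O[Si](C(C)C)(C(C)C)C(C)C)[C@H](C)[C@@](O[Si](CC)(CC)CC)(CO[Si](CC)(CC)CC)[C@H]2OC(=O)CC(C)C | intermediate
38 | C8 aldehyde | C=C1C(=O)O[C@@H]2[C@H]1C[C@@H](O[Si](C(C)C)(C(C)C)C(C)C)[C@H](C)[C@@](O[Si](CC)(CC)CC)(C=O)[C@H]2OC(=O)CC(C)C | intermediate
39 | (E)-1-iodoprop-1-ene | C/C=C/I | starting material
40 | (E)-prop-1-enylchromium dichloride | C/C=C/[Cr](Cl)Cl | intermediate
41 | allylic alcohol (both C8 epimers) | C=C1C(=O)O[C@@H]2[C@H]1C[C@@H](O[Si](C(C)C)(C(C)C)C(C)C)[C@H](C)[C@@](O[Si](CC)(CC)CC)(C(O)/C=C/C)[C@H]2OC(=O)CC(C)C | intermediate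
42 | enone, bis-silyl ether | C=C1C(=O)O[C@@H]2[C@H]1C[C@@H](O[Si](C(C)C)(C(C)C)C(C)C)[C@H](C)[C@@](O[Si](CC)(CC)CC)(C(=O)/C=C/C)[C@H]2OC(=O)CC(C)C | intermediate
43 | CNP0186412.1 | C=C1C(=O)O[C@@H]2[C@H]1C[C@@H](O)[C@H](C)[C@@](O)(C(=O)/C=C/C)[C@H]2OC(=O)CC(C)C | target

**Step count**

Total: 27 steps. Longest linear sequence: 26 steps (steps 1–3 and 5–27 from 1; step 4 prepares bromide 8).

**Steps most likely to fail**

Step 16. The process at risk is facial selection at the aldehyde carbon: the competing chair with the C7 methyl equatorial, which also fits the trans-fused dioxolane best, leads to the C6 epimer; an acetonide may also be opened by the Lewis acid. The fallback sets out from 25: cyclise with Me2AlCl (CH2Cl2, −78 °C), the classical promoter, which should favour the C6-epimeric cycloheptanol F1. Its C6 centre is then inverted by Mitsunobu esterification (PPh3, DIAD, 4-nitrobenzoic acid, toluene) to the inverted 4-nitrobenzoate F2, and methanolysis (K2CO3, MeOH) comes back to the route at 26.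

Step 5. The processes at risk are breakdown of the oxygenated alkenyl metal before addition (β-elimination of silyloxide or silyl migration to carbon) and erosion of chelation control. The fallback sets out from 6: add commercial isopropenylmagnesium bromide (Et2O, −78 °C) under the same chelation control to the isopropenyl carbinol F3. Allylic oxidation of its only allylic C–H position (SeO2 cat., t-BuOOH, CH2Cl2) should give the allylic alcohol F4, and Bu4NF comes back to the route at triol 12.

Step 20. The process at risk is loss of the C1/C8 acetonide together with the C2/C3 one, or incomplete lactonisation. The fallback sets out from 31: hydrolyse both acetonides with aqueous CF3CO2H in THF (lactonisation follows) to the triol lactone F5. Selective silylation of the primary C8 hydroxyl (t-BuMe2SiCl, imidazole) gives the silyl ether F6, and acylation of the secondary C2 hydroxyl with isovaleric anhydride and DMAP gives the isovalerate F7, the tertiary hydroxyl staying free. Cleavage of the primary silyl ether with HF·pyridine at 0 °C comes back to the route at diol 36.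

**Further compounds**

F1 | step 16 | C6-epimeric cycloheptanol (6-OH cis to 7-CH3) | CC1(C)O[C@@H]2/C(=C\C(=O)OC)C[C@H](O)[C@H](C)[C@@]3(COC(C)(C)O3)[C@H]2O1
F2 | step 16 | inverted 4-nitrobenzoate | CC1(C)O[C@@H]2/C(=C\C(=O)OC)C[C@@H](OC(=O)c4ccc(cc4)[N+](=O)[O-])[C@H](C)[C@@]3(COC(C)(C)O3)[C@H]2O1
F3 | step 5 | isopropenyl carbinol | CC(=C)[C@@](O)(CO[Si](C)(C)C(C)(C)C)[C@H]1OC(C)(C)O[C@@H]1C(=O)N(C)C
F4 | step 5 | allylic alcohol, C8 silyl ether | OCC(=C)[C@@](O)(CO[Si](C)(C)C(C)(C)C)[C@H]1OC(C)(C)O[C@@H]1C(=O)N(C)C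
F5 | step 20 | triol lactone | C=C1C(=O)O[C@@H]2[C@H]1C[C@@H](O[Si](C(C)C)(C(C)C)C(C)C)[C@H](C)[C@@](O)(CO)[C@H]2O
F6 | step 20 | C8 tert-butyldimethylsilyl ether | C=C1C(=O)O[C@@H]2[C@H]1C[C@@H](O[Si](C(C)C)(C(C)C)C(C)C)[C@H](C)[C@@](O)(CO[Si](C)(C)C(C)(C)C)[C@H]2O
F7 | step 20 | C2 isovalerate, C8 silyl ether | C=C1C(=O)O[C@@H]2[C@H]1C[C@@H](O[Si](C(C)C)(C(C)C)C(C)C)[C@H](C)[C@@](O)(CO[Si](C)(C)C(C)(C)C)[C@H]2OC(=O)CC(C)C
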